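## The problem

The target, (3R)-8-hydroxy-3-[(6S)-6-hydroxyundecyl]-6-methoxy-3,4-dihydro-1H-isochromen-1-one (21), is a dihydroisocoumarin. Benzene ring A (C4a–C8a) carries a free phenol at C8, hydrogen-bonded to the lactone carbonyl, and a methyl ether at C6. It is fused to the δ-lactone ring B (C1, O2, C3, C4), and C3 bears an unbranched undecyl chain with a secondary hydroxyl at C6'. Apart from ring A the skeleton is one chain (C1–C8a–C4a–C4–C3–C1'…C11'), so the task is chain construction plus one benzannulation or one arene–chain union, with the two ring-A oxygens ending up differentiated. The two stereocentres, C3 (R) and C6' (S), are five methylenes apart. Neither can control the other, and epimers at either centre cannot be expected to separate, so each must be set correctly by a reagent or catalyst at the moment it is made. The lactone does not tolerate alkoxide, ylide or acetylide bases (ring opening, or β-elimination across C3–C4). The electron-rich phenol does not tolerate oxidants, and any β-oxygenated carbonyl intermediate can lose its β-oxygen. The enabling feature is that C3 and C6' are both secondary carbinols whose outward neighbours, C4 and C7', are methylenes. If both are written as allylic methylenes, the segment C4–C3–(C1'–C5')–C6'–C7' is a C2-symmetric 1,7-diol in which the two centres have the same spatial sense. The descriptors differ in 21 only because the benzylic carbon C4 outranks the tether whereas the pentyl group ranks below it. One enantioselective allylation, applied at both ends of heptane-1,7-diol (1), can therefore set both centres.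

## Retrosynthesis

**Ring B last (21 ⇒ 19).** The C1–O2 bond and the two O–Si bonds are cut, leading through triol ester 20 to the bis-silyl methyl salicylate 19. Closing the lactone at the end keeps it away from every basic reagent of the route. The alternative of carrying ring B from an earlier stage would expose the C4 protons and the acyl–oxygen bond to ylide and acetylide. The forward step asks only for acid that removes two secondary silyl ethers and lets the C3 hydroxyl close a six-membered ring on the neighbouring ester.

**Side-chain saturation (19 ⇒ 18).** A C8'=C9' double bond is introduced retrosynthetically, giving 18. This lets the pentyl terminus come from an olefination of a two-carbon stub, which is what an allyl group leaves after oxidative cleavage. The forward hydrogenation must spare the arene, the ester and the silyl ethers.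

**Ring A by [4+2] (18 ⇒ 11 + 15).** Ring A is cut at C4a–C5 and C8–C8a, giving ynoate 11 and the oxygenated diene 15, with cycloadduct 16 and aryl silyl ether 17 on the way.
- The neighbouring cut at C4–C4a (aryl–alkyl coupling) would need a C4 nucleophile β to an oxygen, which eliminates.
- The classical cut at C3–C4 (benzylic anion plus aldehyde) would use that bond without catalyst control, whereas here it is reserved for the allylation.
- The cycloaddition keeps the C4 methylene exactly as the allylation delivers it. It also brings the C6 methyl ether, the C8 phenol and the C1 ester in one operation, already differentiated.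
- The precursors are acyclic. The forward reaction needs regiocontrol, which the ester polarisation of 11 supplies, and aromatisation by loss of the alkoxy group from the ketene-acetal carbon.

**The diene (15 ⇒ 13 ⇒ 12).** The O–Si bond of 15 is cut to lithium dienolate 14, which comes from γ-deprotonation of enol ether 13. Compound 13 is the O-methyl enol ether of methyl acetoacetate 12. The four carbons of 12 become C8, C7, C6 and C5.

**Ynoate to aldehyde (11 ⇒ 9 ⇒ 8).** The C1–C8a bond is cut (C-acylation of acetylide 10), then the C4a≡C8a unit is traced to the aldehyde carbon of 8 by a one-carbon homologation. The aldehyde carbon becomes C4a. Two short, standard steps convert the product of an alkene cleavage into the dienophile.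

**Desymmetrisation (8 ⇒ 7).** The C8'=C9' bond is cut (Wittig propylidenation), revealing the C2-symmetric dialdehyde 7. Because the two formyl groups are homotopic, olefination of either gives the same compound 8. The price is a statistical distribution, so the forward step limits the ylide and recycles 7.

**Dialdehyde to diol (7 ⇒ 5 ⇒ 4).** Both terminal C=C bonds are restored (double ozonolysis through bis-ozonide 6) and the silyl ethers removed, giving the diene-diol 4. Silyl protection is chosen because it survives ozone, ylide, acetylide and heat, and falls off in the final acid step.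

**Key disconnection (4 ⇒ 1 + 2).** The C3–C4 and C6'–C7' bonds are cut at once, giving heptane-1,7-diol 1 and two molecules of allyl acetate 2, with mono-adduct 3 as the half-way stage. Working from the diol oxidation level avoids heptanedial, which is prone to intramolecular aldol. A C2-symmetric ligand sets both centres, and the forward reaction must deliver the same facial sense at two remote termini.

## Roads not taken

**Alternative 1:** Ring B is cut at C4–C4a and C1–C8a, so the arene arrives as aryne A2 (3,5-dimethoxybenzyne) and the whole chain, with both carbinols, as β-lactone A1.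
- Forward step: the lithium enolate of A1 would add through its α-carbon (the future C4) to the aryne carbon remote from the flanking methoxy group. The aryl anion at the future C8a would close on the lactone carbonyl, and the fused cyclobutoxide would open to the six-membered lactone A3.
- Merits: convergence is the highest of all the plans. Ring B and two C–C bonds form in one step, and the arene oxygenation is bought.
- Weak points: aryne insertion into an acyl–carbon bond is established for β-keto esters and similar stabilised enolates, not for β-lactone enolates. These open by β-elimination to the unsaturated carboxylate well below ambient temperature. The usual aryne sources need either fluoride near room temperature or a strong amide base that also attacks the lactone. A3 carries methyl ethers at both O6 and O8, so a chelation-directed cleavage at O8 remains. A1 holds both stereocentres, so its own synthesis must still solve the remote 1,7-problem.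
- Comparison: if the insertion worked, the endgame would be shorter than the five operations the adopted plan spends on rings A and B (steps 5, 6, 9, 10, 11), and it would avoid a thermal cycloaddition. The adopted plan sets against this a close precedent for every step, a lactone formed after all basic steps, and both stereocentres from one catalytic reaction.

**Alternative 2:** Ring A is cut at C4a–C8a, leaving the diketo-dioxinone A4, an acetone-masked triketo acid.
- Forward step: triethylamine promotes aldol addition of the dioxinone α-carbon to the distal ketone, and dehydration gives the aromatic benzodioxinone A5.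
- Merits: the aromatisation runs at ambient temperature, which is milder than the 120–130 °C of step 9. The oxygenation pattern is inherent. The phenol para to the carboxyl is free while the ortho one is masked, so the later O-methylation is unambiguous. In mildness and in certainty of the ring-A pattern this road is better.
- Weak points: A4 needs two Claisen-type acylations with an activated β-silyloxy acid, and such polycarbonyl chains are labile. The β-silyloxy ketone at the future C4a can lose silanol under the same amine base. A separate methylation and a desilylation/lactonisation follow the key step. Both stereocentres must already be in the acyl donor.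
- Comparison: the adopted plan has fewer operations on ring A, since one benzannulation delivers methyl ether, phenol and ester together. It avoids polyketone handling and draws both stereocentres from one step.

**Alternative 3:** Ring B is cut at C1–O2/O2–C3 by removing the ring oxygen, giving the five-membered ketone A6, which racemises at C2.
- Forward step: a Baeyer–Villiger monooxygenase (flavin, NADPH, O2) would oxidise only the (2R)-epimer with migration of the alkyl carbon, giving lactone A7 by dynamic kinetic resolution.
- Merits: C3 is set with enzyme-level selectivity from a racemate. A6 is easy to make by alkylation of the dimethoxyindanone. There is no statistical step and no thermal cycloaddition. In these respects the road is shorter and probably more selective at C3 than a single catalytic allylation.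
- Weak points: the chemical Baeyer–Villiger reaction of 1-indanones favours aryl migration, the more so with an electron-rich dimethoxyaryl group, so the regiochemistry depends entirely on the enzyme. This resolution is known for small 2-alkyl groups, whereas A6 has an eleven-carbon lipophilic chain, a free carbinol and a methoxy group peri to the ketone. Racemisation needs a basic medium in which the product lactone can hydrolyse. C6' needs a separate asymmetric step, and the O8 methyl ether must still be cleaved selectively.
- Comparison: the adopted plan does not depend on enzyme acceptance of an untested substrate, and it sets C3 and C6' with one catalyst.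

Key step: step 1

Assumption: the (S)-configured bisphosphine is taken to give the (R) carbinol from an unbranched alkyl aldehyde; if the sense proves opposite, the antipodal ligand is used and nothing else changes.

Assumption: the ketene-acetal geometry of diene 15 is left unassigned, because that carbon becomes aromatic C8.

## Route

Step 1
Reactants: 1 heptane-1,7-diol; 2 allyl acetate
Product: 4 (4R,10R)-trideca-1,12-diene-4,10-diol, via (7R)-dec-9-ene-1,7-diol 3 (not isolated)
Conditions: [Ir(cod)Cl]2 (5 mol%), (S)-Cl,MeO-BIPHEP (10 mol%), 4-chloro-3-nitrobenzoic acid (20 mol%), Cs2CO3 (40 mol%), 2 (10 equiv), 1,4-dioxane, 90 °C, sealed vessel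
Reagents that add atoms: none
Why: The reaction type is the iridium-catalysed transfer-hydrogenative carbonyl allylation from the alcohol oxidation level, run two-directionally on a 1,n-glycol. [Ir(cod)Cl]2, the bisphosphine, the nitrobenzoic acid and 2 assemble an ortho-cyclometalated π-allyl C,O-benzoate complex of trivalent iridium; a primary hydroxyl of 1 binds as alkoxide and undergoes β-hydride elimination to the aldehyde and an iridium hydride, the σ-allyl form adds to the aldehyde through a closed six-membered chair transition state, and base-assisted deprotonation of the hydride to univalent iridium followed by oxidative addition of 2 regenerates the allyl complex, with acetic acid as the only by-product. The first pass gives 3, whose remaining primary hydroxyl enters the same cycle to give 4; no ring is closed. Both new stereocentres (C4 and C10 of 4, the later C3 and C6') are set by the C2-symmetric bisphosphine alone, which exposes the same enantiotopic face of each transient aldehyde. The termini are seven atoms apart, so neither a lactol (it would be eight-membered) nor the first carbinol can bias the second addition, and the two events are independent. Chemoselectivity rests on the homoallylic products being poor hydrogen donors, since the olefin occupies the coordination site needed for β-hydride elimination, and the excess of 2 drives both ends to completion. A wrong-sense addition at either end gives the meso diol, so 4 should have a higher enantiomeric purity than a single addition would give (for illustration, two independent 96:4 events would give about 92:8 C2 to meso with the C2 part nearly enantiopure). The meso isomer has insulated centres and cannot be relied on to separate, so the per-terminus selectivity fixes the diastereomeric purity of everything downstream and is assayed at this stage (bis-Mosher ester, 19F NMR).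

Step 2
Reactants: 4 (4R,10R)-trideca-1,12-diene-4,10-diol
Product: 5 (4R,10R)-4,10-bis(tert-butyldimethylsilyloxy)trideca-1,12-diene
Conditions: TBSCl (2.6 equiv), imidazole (5 equiv), DMF, rt
Reagents that add atoms: tert-butyldimethylsilyl chloride, CC(C)(C)[Si](C)(C)Cl
Why: Standard silylation of two unhindered secondary alcohols; no stereocentre is touched, and the silyl ethers tolerate ozone, ylide, acetylide and heating and are removed by acid in step 11.

Step 3
Reactants: 5 (4R,10R)-4,10-bis(tert-butyldimethylsilyloxy)trideca-1,12-diene
Product: 7 (3R,9R)-3,9-bis(tert-butyldimethylsilyloxy)undecanedial, via bis-ozonide 6 (not isolated)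
Conditions: O3, CH2Cl2, −78 °C; then PPh3 (2.4 equiv), −78 °C → rt
Reagents that add atoms: ozone, [O-][O+]=O
Why: Ozonolysis of both terminal alkenes with reductive work-up; the two-directional cleavage keeps the C2 symmetry, and the neutral phosphine reduction avoids β-elimination of the silyloxy groups, so 7 is used promptly.

Step 4
Reactants: 7 (3R,9R)-3,9-bis(tert-butyldimethylsilyloxy)undecanedial
Product: 8 (3R,9R,11Z)-3,9-bis(tert-butyldimethylsilyloxy)tetradec-11-enal
Conditions: n-PrPPh3Br (0.85 equiv), NaN(SiMe3)2 (0.8 equiv), THF, 0 °C; ylide added dropwise to 7 in THF, −78 °C → 0 °C; unreacted 7 recovered and resubmitted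
Reagents that add atoms: propyltriphenylphosphonium bromide, CCC[P+](c1ccccc1)(c1ccccc1)c1ccccc1.[Br-]
Why: Wittig olefination with a non-stabilised, lithium-free ylide (Z-selective, although the geometry is erased in step 10); the formyl groups of 7 are homotopic, so mono-olefination gives a single compound, and the sub-stoichiometric ylide biases the statistical mixture towards 8 and recoverable 7. The theoretical ceiling of a single pass is one half.

Step 5
Reactants: 8 (3R,9R,11Z)-3,9-bis(tert-butyldimethylsilyloxy)tetradec-11-enal
Product: 9 (4R,10R,12Z)-4,10-bis(tert-butyldimethylsilyloxy)pentadec-12-en-1-yne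
Conditions: dimethyl (1-diazo-2-oxopropyl)phosphonate (1.3 equiv), K2CO3 (2 equiv), MeOH, 0 °C → rt
Reagents that add atoms: dimethyl (1-diazo-2-oxopropyl)phosphonate, CC(=O)C(=[N+]=[N-])P(=O)(OC)OC
Why: Seyferth–Gilbert homologation in the Ohira–Bestmann variant; the mild carbonate conditions convert the aldehyde carbon (future C4a) into an alkyne carbon and add the future C8a, and the carbinol centres are not α to the carbonyl and so cannot epimerise.

Step 6
Reactants: 9 (4R,10R,12Z)-4,10-bis(tert-butyldimethylsilyloxy)pentadec-12-en-1-yne
Product: 11 methyl (5R,11R,13Z)-5,11-bis(tert-butyldimethylsilyloxy)hexadec-13-en-2-ynoate, via lithium acetylide 10 (not isolated)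
Conditions: n-BuLi (1.1 equiv), THF, −78 °C; then ClCO2Me (1.5 equiv), −78 → 0 °C
Reagents that add atoms: methyl chloroformate, COC(=O)Cl
Why: Deprotonation of the terminal alkyne and C-acylation of the acetylide with a chloroformate install C1 and activate the alkyne as a dienophile; silyl ethers and the isolated alkene are inert.

Step 7
Reactants: 12 methyl acetoacetate
Product: 13 methyl (2E)-3-methoxybut-2-enoate
Conditions: HC(OMe)3 (1.1 equiv), H2SO4 (cat.), MeOH, rt; distillation
Reagents that add atoms: trimethyl orthoformate, COC(OC)OC
Why: Acid-catalysed ketalisation of the ketone and loss of methanol give the conjugated enol ether, the (E) isomer being the thermodynamic product.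

Step 8
Reactants: 13 methyl (2E)-3-methoxybut-2-enoate
Product: 15 1,3-dimethoxy-1-(trimethylsilyloxy)buta-1,3-diene, via lithium dienolate 14 (not isolated)
Conditions: LiN(i-Pr)2 (1.1 equiv), THF, −78 °C; then Me3SiCl (1.2 equiv), −78 °C → rt; filtration under argon, bulb-to-bulb distillation, used at once
Reagents that add atoms: chlorotrimethylsilane, C[Si](C)(C)Cl
Why: Kinetic γ-deprotonation of the β-methoxy crotonate gives the extended dienolate, which is silylated on oxygen to the vinylketene acetal (Brassard diene); the diene is moisture-sensitive and is prepared fresh.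

Step 9
Reactants: 11 methyl (5R,11R,13Z)-5,11-bis(tert-butyldimethylsilyloxy)hexadec-13-en-2-ynoate; 15 1,3-dimethoxy-1-(trimethylsilyloxy)buta-1,3-diene
Product: 18 methyl 2-[(2R,8R,10Z)-2,8-bis(tert-butyldimethylsilyloxy)tridec-10-en-1-yl]-6-hydroxy-4-methoxybenzoate, via cyclohexadiene cycloadduct 16 (not isolated), via aryl trimethylsilyl ether 17 (not isolated)
Conditions: 15 (3 equiv, in portions), toluene, 120–130 °C, sealed tube; then 1 M HCl, THF, 0 °C, brief
Reagents that add atoms: none
Why: Diels–Alder benzannulation of an alkynoate with a vinylketene acetal: the nucleophilic CH2 terminus of 15 bonds to the β-carbon of 11 (C4a–C5) and the acetal carbon to the α-carbon (C8–C8a), so the ester polarisation fixes the regiochemistry. Adduct 16 aromatises by 1,4-loss of methanol to 17, whose aryl silyl ether is hydrolysed by brief dilute acid while the secondary silyl ethers survive, giving the C8 phenol and C6 methyl ether already differentiated.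

Step 10
Reactants: 18 methyl 2-[(2R,8R,10Z)-2,8-bis(tert-butyldimethylsilyloxy)tridec-10-en-1-yl]-6-hydroxy-4-methoxybenzoate
Product: 19 methyl 2-[(2R,8S)-2,8-bis(tert-butyldimethylsilyloxy)tridecyl]-6-hydroxy-4-methoxybenzoate
Conditions: H2 (1 atm), Pd/C (10%), EtOAc, rt
Reagents that add atoms: none
Why: Heterogeneous hydrogenation of the isolated disubstituted alkene; arene, ester and silyl ethers are inert in ethyl acetate, and the descriptor at the side-chain carbinol changes from R to S only because the saturated pentyl group now ranks below the tether.

Step 11
Reactants: 19 methyl 2-[(2R,8S)-2,8-bis(tert-butyldimethylsilyloxy)tridecyl]-6-hydroxy-4-methoxybenzoate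
Product: 21 (3R)-8-hydroxy-3-[(6S)-6-hydroxyundecyl]-6-methoxy-3,4-dihydro-1H-isochromen-1-one, via dihydroxy ester 20 (not isolated)
Conditions: HCl (1.25 M in MeOH), rt; evaporation; then p-TsOH·H2O (10 mol%), toluene, 60 °C
Reagents that add atoms: none
Why: Acid methanolysis removes both silyl ethers, and the freed C3 hydroxyl of 20 then closes on the ortho ester by acid-catalysed 6-exo-trig transesterification with loss of methanol; the aryl methyl ether and both carbinol centres are unaffected, and the remote C6' hydroxyl cannot form a comparably favoured ring.

## Compound list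

1 | heptane-1,7-diol | OCCCCCCCO | starting material
2 | allyl acetate (prop-2-en-1-yl acetate) | C=CCOC(C)=O | starting material
3 | (7R)-dec-9-ene-1,7-diol | C=CC[C@H](O)CCCCCCO | intermediate (not isolated)
4 | (4R,10R)-trideca-1,12-diene-4,10-diol | C=CC[C@H](O)CCCCC[C@@H](O)CC=C | intermediate
5 | (4R,10R)-4,10-bis(tert-butyldimethylsilyloxy)trideca-1,12-diene | C=CC[C@H](O[Si](C)(C)C(C)(C)C)CCCCC[C@@H](O[Si](C)(C)C(C)(C)C)CC=C | intermediate
6 | 3,3'-[(2R,8R)-2,8-bis(tert-butyldimethylsilyloxy)nonane-1,9-diyl]bis(1,2,4-trioxolane) (bis-ozonide of 5, ring carbons unassigned) | C1OOC(C[C@H](O[Si](C)(C)C(C)(C)C)CCCCC[C@@H](O[Si](C)(C)C(C)(C)C)CC2OCOO2)O1 | intermediate (not isolated)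
7 | (3R,9R)-3,9-bis(tert-butyldimethylsilyloxy)undecanedial | O=CC[C@H](O[Si](C)(C)C(C)(C)C)CCCCC[C@@H](O[Si](C)(C)C(C)(C)C)CC=O | intermediate
8 | (3R,9R,11Z)-3,9-bis(tert-butyldimethylsilyloxy)tetradec-11-enal | O=CC[C@H](O[Si](C)(C)C(C)(C)C)CCCCC[C@@H](O[Si](C)(C)C(C)(C)C)C/C=C\CC | intermediate
9 | (4R,10R,12Z)-4,10-bis(tert-butyldimethylsilyloxy)pentadec-12-en-1-yne | C#CC[C@H](O[Si](C)(C)C(C)(C)C)CCCCC[C@@H](O[Si](C)(C)C(C)(C)C)C/C=C\CC | intermediate
10 | [(4R,10R,12Z)-4,10-bis(tert-butyldimethylsilyloxy)pentadec-12-en-1-yn-1-yl]lithium (lithium acetylide of 9) | [Li]C#CC[C@H](O[Si](C)(C)C(C)(C)C)CCCCC[C@@H](O[Si](C)(C)C(C)(C)C)C/C=C\CC | intermediate (not isolated)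
11 | methyl (5R,11R,13Z)-5,11-bis(tert-butyldimethylsilyloxy)hexadec-13-en-2-ynoate | COC(=O)C#CC[C@H](O[Si](C)(C)C(C)(C)C)CCCCC[C@@H](O[Si](C)(C)C(C)(C)C)C/C=C\CC | intermediate
12 | methyl acetoacetate (methyl 3-oxobutanoate) | CC(=O)CC(=O)OC | starting material
13 | methyl (2E)-3-methoxybut-2-enoate | CO/C(C)=C/C(=O)OC | intermediate
14 | lithium 1,3-dimethoxybuta-1,3-dien-1-olate | [Li]OC(OC)=CC(OC)=C | intermediate (not isolated)
15 | 1,3-dimethoxy-1-(trimethylsilyloxy)buta-1,3-diene (Brassard diene, ketene-acetal geometry unassigned) | C=C(OC)C=C(OC)O[Si](C)(C)C | intermediate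
16 | methyl 2-[(2R,8R,10Z)-2,8-bis(tert-butyldimethylsilyloxy)tridec-10-en-1-yl]-4,6-dimethoxy-6-(trimethylsilyloxy)cyclohexa-1,4-diene-1-carboxylate (C6 epimers) | COC(=O)C1=C(C[C@H](O[Si](C)(C)C(C)(C)C)CCCCC[C@@H](O[Si](C)(C)C(C)(C)C)C/C=C\CC)CC(OC)=CC1(OC)O[Si](C)(C)C | intermediate (not isolated)
17 | methyl 2-[(2R,8R,10Z)-2,8-bis(tert-butyldimethylsilyloxy)tridec-10-en-1-yl]-4-methoxy-6-(trimethylsilyloxy)benzoate | COC(=O)c1c(C[C@H](O[Si](C)(C)C(C)(C)C)CCCCC[C@@H](O[Si](C)(C)C(C)(C)C)C/C=C\CC)cc(OC)cc1O[Si](C)(C)C | intermediate (not isolated)
18 | methyl 2-[(2R,8R,10Z)-2,8-bis(tert-butyldimethylsilyloxy)tridec-10-en-1-yl]-6-hydroxy-4-methoxybenzoate | COC(=O)c1c(C[C@H](O[Si](C)(C)C(C)(C)C)CCCCC[C@@H](O[Si](C)(C)C(C)(C)C)C/C=C\CC)cc(OC)cc1O | intermediate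
19 | methyl 2-[(2R,8S)-2,8-bis(tert-butyldimethylsilyloxy)tridecyl]-6-hydroxy-4-methoxybenzoate | COC(=O)c1c(C[C@H](O[Si](C)(C)C(C)(C)C)CCCCC[C@@H](O[Si](C)(C)C(C)(C)C)CCCCC)cc(OC)cc1O | intermediate
20 | methyl 2-[(2R,8S)-2,8-dihydroxytridecyl]-6-hydroxy-4-methoxybenzoate | COC(=O)c1c(C[C@H](O)CCCCC[C@@H](O)CCCCC)cc(OC)cc1O | intermediate (not isolated)
21 | (3R)-8-hydroxy-3-[(6S)-6-hydroxyundecyl]-6-methoxy-3,4-dihydro-1H-isochromen-1-one | CCCCC[C@H](O)CCCCC[C@@H]1Cc2cc(OC)cc(O)c2C(=O)O1 | target

## Step count and risks

Total step count: 11. Longest linear sequence: 9 (steps 1–6 and 9–11, from heptane-1,7-diol 1). The diene branch (steps 7 and 8) is 2 steps from methyl acetoacetate 12.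

**Step 1 (key step).** The second terminus may stall at mono-adduct 3. More seriously, facial selectivity may erode at 90 °C, which feeds a meso diol that co-elutes with 4 and would carry through the whole route as an inseparable diastereomer. The fallback moves to stoichiometric reagent control at the aldehyde oxidation level and low temperature. From 1, Swern oxidation ((COCl)2, DMSO, Et3N, CH2Cl2, −78 °C) would give heptanedial F1, used crude at once. Two-directional allylboration follows with B-allyldiisopinocampheylborane, (−)-Ipc2B(allyl), made from (−)-B-methoxydiisopinocampheylborane and CH2=CHCH2MgBr with the magnesium salts filtered off, in Et2O at −100 °C. This reagent is the enantiomer expected to give the (R) carbinol from an unbranched aldehyde. Oxidative work-up (NaOH, H2O2) returns to the route at 4. This fallback does not make the meso isomer separable either, so the stereochemical assay at 4 remains the gate.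

**Step 4.** Over-olefination at both formyl groups can occur, as can base-induced loss of silanol from the β-silyloxy aldehyde during reaction or recovery. Either would keep the step well below its statistical ceiling. The fallback keeps both ends equivalent for one more step and differentiates them on a robust diyne.
- From 7, Ohira–Bestmann homologation at both termini would give (4R,10R)-4,10-bis(tert-butyldimethylsilyloxy)trideca-1,12-diyne F2.
- Mono-C-ethylation (n-BuLi 1.0 equiv, THF, −78 °C; EtI, DMPU, → rt) would give (4R,10R)-4,10-bis(tert-butyldimethylsilyloxy)pentadeca-1,12-diyne F3. Unreacted F2 is stable and recyclable.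
- Deprotonation of the remaining terminal alkyne and acylation with ClCO2Me would give methyl (5R,11R)-5,11-bis(tert-butyldimethylsilyloxy)hexadeca-2,13-diynoate F4.
- Benzannulation with 15 as in step 9 (the unactivated internal alkyne is not a dienophile) would give methyl 2-[(2R,8R)-2,8-bis(tert-butyldimethylsilyloxy)tridec-10-yn-1-yl]-6-hydroxy-4-methoxybenzoate F5.
- Exhaustive hydrogenation (H2, Pd/C, EtOAc) reduces the alkyne to the alkane and comes back to the route at 19.

**Step 9.** The β-alkyl ynoate may be too slow a dienophile to compete with thermal decomposition of the silyl ketene acetal. Aromatisation may also proceed partly with loss of the silyloxy group instead of the methoxy group, scrambling the C8 phenol and its methyl ether. The fallback uses a robust cyclic diene and an irreversible retro-cycloaddition (Alder–Rickert).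
- From 11, heating with 1,5-dimethoxycyclohexa-1,4-diene (conjugating in situ, 180 °C, sealed) would give, after extrusion of ethene from the bicyclic adduct, methyl 2-[(2R,8R,10Z)-2,8-bis(tert-butyldimethylsilyloxy)tridec-10-en-1-yl]-4,6-dimethoxybenzoate F6.
- Hydrogenation as in step 10 would give methyl 2-[(2R,8S)-2,8-bis(tert-butyldimethylsilyloxy)tridecyl]-4,6-dimethoxybenzoate F7.
- Acid treatment as in step 11 would give (3R)-3-[(6S)-6-hydroxyundecyl]-6,8-dimethoxy-3,4-dihydro-1H-isochromen-1-one F8, the same compound as A7.
- Chelation-directed cleavage of the methyl ether peri to the lactone carbonyl with BCl3 (CH2Cl2, −78 → 0 °C) comes back to the route at 21, one step longer than the main line.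

**Step 5.** Under carbonate in methanol the β-silyloxy aldehyde may lose silanol to the enal faster than it is homologated. The fallback avoids alkoxide base at the aldehyde stage. From 8, dibromo-olefination (CBr4, PPh3, Et3N, CH2Cl2, 0 °C) would give (4R,10R,12Z)-1,1-dibromo-4,10-bis(tert-butyldimethylsilyloxy)pentadeca-1,12-diene F9. Treatment with n-BuLi (2.2 equiv, THF, −78 °C) and trapping of the resulting acetylide with ClCO2Me (Corey–Fuchs sequence) comes back to the route at 11, bypassing 9.

## Further compounds

F1 | step 1 | heptanedial | O=CCCCCCC=O
F2 | step 4 | (4R,10R)-4,10-bis(tert-butyldimethylsilyloxy)trideca-1,12-diyne | C#CC[C@H](O[Si](C)(C)C(C)(C)C)CCCCC[C@@H](O[Si](C)(C)C(C)(C)C)CC#C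
F3 | step 4 | (4R,10R)-4,10-bis(tert-butyldimethylsilyloxy)pentadeca-1,12-diyne | C#CC[C@H](O[Si](C)(C)C(C)(C)C)CCCCC[C@@H](O[Si](C)(C)C(C)(C)C)CC#CCC
F4 | step 4 | methyl (5R,11R)-5,11-bis(tert-butyldimethylsilyloxy)hexadeca-2,13-diynoate | COC(=O)C#CC[C@H](O[Si](C)(C)C(C)(C)C)CCCCC[C@@H](O[Si](C)(C)C(C)(C)C)CC#CCC
F5 | step 4 | methyl 2-[(2R,8R)-2,8-bis(tert-butyldimethylsilyloxy)tridec-10-yn-1-yl]-6-hydroxy-4-methoxybenzoate | COC(=O)c1c(C[C@H](O[Si](C)(C)C(C)(C)C)CCCCC[C@@H](O[Si](C)(C)C(C)(C)C)CC#CCC)cc(OC)cc1O
F6 | step 9 | methyl 2-[(2R,8R,10Z)-2,8-bis(tert-butyldimethylsilyloxy)tridec-10-en-1-yl]-4,6-dimethoxybenzoate | COC(=O)c1c(C[C@H](O[Si](C)(C)C(C)(C)C)CCCCC[C@@H](O[Si](C)(C)C(C)(C)C)C/C=C\CC)cc(OC)cc1OC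
F7 | step 9 | methyl 2-[(2R,8S)-2,8-bis(tert-butyldimethylsilyloxy)tridecyl]-4,6-dimethoxybenzoate | COC(=O)c1c(C[C@H](O[Si](C)(C)C(C)(C)C)CCCCC[C@@H](O[Si](C)(C)C(C)(C)C)CCCCC)cc(OC)cc1OC
F8 | step 9 | (3R)-3-[(6S)-6-hydroxyundecyl]-6,8-dimethoxy-3,4-dihydro-1H-isochromen-1-one | CCCCC[C@H](O)CCCCC[C@@H]1Cc2cc(OC)cc(OC)c2C(=O)O1
F9 | step 5 | (4R,10R,12Z)-1,1-dibromo-4,10-bis(tert-butyldimethylsilyloxy)pentadeca-1,12-diene | BrC(Br)=CC[C@H](O[Si](C)(C)C(C)(C)C)CCCCC[C@@H](O[Si](C)(C)C(C)(C)C)C/C=C\CC
A1 | alternative 1 | (4R)-4-[(6S)-6-(tert-butyldimethylsilyloxy)undecyl]oxetan-2-one | CCCCC[C@H](O[Si](C)(C)C(C)(C)C)CCCCC[C@@H]1CC(=O)O1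
A2 | alternative 1 | 3,5-dimethoxybenzyne (1,2-didehydro-3,5-dimethoxybenzene) | COC1=CC(OC)=CC#C1
A3 | alternative 1 | (3R)-3-[(6S)-6-(tert-butyldimethylsilyloxy)undecyl]-6,8-dimethoxy-3,4-dihydro-1H-isochromen-1-one | CCCCC[C@H](O[Si](C)(C)C(C)(C)C)CCCCC[C@@H]1Cc2cc(OC)cc(OC)c2C(=O)O1
A4 | alternative 2 | 6-[(6R,12S)-6,12-bis(tert-butyldimethylsilyloxy)-2,4-dioxoheptadecyl]-2,2-dimethyl-4H-1,3-dioxin-4-one | CCCCC[C@H](O[Si](C)(C)C(C)(C)C)CCCCC[C@@H](O[Si](C)(C)C(C)(C)C)CC(=O)CC(=O)CC1=CC(=O)OC(C)(C)O1
A5 | alternative 2 | 7-hydroxy-2,2-dimethyl-5-[(2R,8S)-2,8-bis(tert-butyldimethylsilyloxy)tridecyl]-4H-1,3-benzodioxin-4-one | CCCCC[C@H](O[Si](C)(C)C(C)(C)C)CCCCC[C@@H](O[Si](C)(C)C(C)(C)C)Cc1cc(O)cc2OC(C)(C)OC(=O)c12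
A6 | alternative 3 | 2-[(6S)-6-hydroxyundecyl]-5,7-dimethoxy-2,3-dihydro-1H-inden-1-one (C2 epimers in equilibrium) | CCCCC[C@H](O)CCCCCC1Cc2cc(OC)cc(OC)c2C1=O
A7 | alternative 3 | (3R)-3-[(6S)-6-hydroxyundecyl]-6,8-dimethoxy-3,4-dihydro-1H-isochromen-1-one | CCCCC[C@H](O)CCCCC[C@@H]1Cc2cc(OC)cc(OC)c2C(=O)O1
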